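**Strategy.** The plan reads the O1–C2–C(OH)Me2 edge of the dihydrobenzofuran ring (ring oxygen, S-configured C2, exocyclic carbinol carbon) as the rearranged O1–CMe2–CH(OH) edge of a 2,2-dimethylchroman-3-ol. Triflation of the (3R)-carbinol lets O1 displace the leaving group from behind, and water opens the bridged oxiranium ion at the gem-dimethyl carbon. One operation contracts the pyran to the furan ring, forms the O1–C2 and tertiary C–OH bonds and sets C2 by a single inversion. The precursor is 8-acetyl-7-methoxy-5-(methoxymethoxy)-2,2-dimethylchroman-3-ol, made in enantioenriched form from the chromene by Mn(salen) epoxidation and benzylic hydrogenolysis. Claisen–Schmidt condensation and MOM removal complete the chalcone.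

Key step: step 5

Assumption: the (R,R)-Mn(salen) catalyst is taken to give the (3R,4R)-oxide of chromene 5, as it does with simple 2,2-dimethyl-2H-chromenes; the configuration of 7 should be confirmed (e.g. Mosher esters) before step 5.

Remark on numbering: in the chromans 5–9 the acetyl sits on C8; it is C7 only in the dihydrobenzofurans 10–14.

Remark on the annulation: the only free hydroxyl of 2 is hydrogen-bonded to the acetyl group, and such phenols react poorly with enals, so the chromene is built by the propargyl ether Claisen route.

Step 1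
Reactants: 1 1-(2,4-dihydroxy-6-methoxyphenyl)ethanone
Product: 2 1-[2-hydroxy-6-methoxy-4-(methoxymethoxy)phenyl]ethanone
Conditions: MOMCl (1.1 equiv), K2CO3, acetone, 0 °C to rt
Reagents that add atoms: chloromethyl methyl ether (MOMCl), COCCl
Why: Williamson-type O-alkylation (MOM protection); the 4-OH is the more acidic, non-chelated phenol, whereas the 2-OH is tied up in a hydrogen bond to the acetyl carbonyl and should stay free with one equivalent of electrophile.

Step 2
Reactants: 2 1-[2-hydroxy-6-methoxy-4-(methoxymethoxy)phenyl]ethanone; 3 3-chloro-3-methylbut-1-yne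
Product: 5 1-[7-methoxy-5-(methoxymethoxy)-2,2-dimethyl-2H-chromen-8-yl]ethanone, via propargyl ether 4 (not isolated)
Conditions: K2CO3, KI, CuI (cat.), DMF, 65 °C; then solvent exchange to o-xylene, 140 °C
Reagents that add atoms: none
Why: Copper-assisted O-propargylation of the remaining phenoxide, then aromatic propargyl Claisen rearrangement onto C3 (the only unsubstituted ortho carbon), 1,5-hydrogen shift and oxa-6π electrocyclisation, is the standard route to 2,2-dimethyl-2H-chromenes and needs only neutral heating, which the MOM ether and the ketone tolerate.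

Step 3
Reactants: 5 1-[7-methoxy-5-(methoxymethoxy)-2,2-dimethyl-2H-chromen-8-yl]ethanone
Product: 6 1-[(3R,4R)-3,4-epoxy-7-methoxy-5-(methoxymethoxy)-2,2-dimethyl-3,4-dihydro-2H-chromen-8-yl]ethanone
Conditions: (R,R)-Jacobsen Mn(salen)Cl (5 mol%), NMO, mCPBA, CH2Cl2, −78 °C; cold aq. NaOH wash, filtration through basic alumina, used crude
Reagents that add atoms: 3-chloroperoxybenzoic acid (mCPBA), OOC(=O)c1cccc(Cl)c1
Why: Jacobsen–Katsuki epoxidation; aryl-conjugated cis-alkenes of 2,2-dimethyl-2H-chromenes are its best substrate class, the catalyst chirality fixes C3 and C4 in one oxygen transfer (expected 3R,4R with the R,R ligand), and the anhydrous low-temperature mCPBA/NMO variant avoids hypochlorite (ring chlorination, haloform cleavage of the methyl ketone) and spares the acid-labile benzylic epoxide.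

Step 4
Reactants: 6 1-[(3R,4R)-3,4-epoxy-7-methoxy-5-(methoxymethoxy)-2,2-dimethyl-3,4-dihydro-2H-chromen-8-yl]ethanone
Product: 7 1-[(3R)-3-hydroxy-7-methoxy-5-(methoxymethoxy)-2,2-dimethyl-3,4-dihydro-2H-chromen-8-yl]ethanone
Conditions: H2 (1 atm), 10% Pd/C, Et3N (trace), EtOAc, rt
Reagents that add atoms: none
Why: Palladium-catalysed hydrogenolysis cleaves only the activated benzylic C4–O bond of the epoxide, so the C3–O bond and its R configuration are carried over unchanged; the amine buffer suppresses acid-induced rearrangement, and the twisted, di-ortho-substituted aryl ketone should be reduced much more slowly.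

Step 5
Reactants: 7 1-[(3R)-3-hydroxy-7-methoxy-5-(methoxymethoxy)-2,2-dimethyl-3,4-dihydro-2H-chromen-8-yl]ethanone
Product: 10 1-[(2S)-2-(2-hydroxypropan-2-yl)-6-methoxy-4-(methoxymethoxy)-2,3-dihydro-1-benzofuran-7-yl]ethanone, via chromanyl triflate 8 (not isolated), via oxiranium triflate 9 (not isolated)
Conditions: Tf2O (1.2 equiv), 2,6-lutidine (3 equiv), CH2Cl2, −78 °C; then THF–H2O (4:1, large excess) added at −40 °C, warm to rt
Reagents that add atoms: water, O
Why: O-Triflation of the C3 carbinol is followed, on warming in the aqueous medium, by intramolecular displacement: in the half-chair with the triflate pseudo-equatorial the O1–C2 bond is antiperiplanar to C3–OTf, so O1 attacks C3 from the rear (3-exo-tet closure, which also completes the five-membered O1–C3–C4–C4a–C8a ring) and gives the bridged oxiranium ion 9. Water then opens 9 at the gem-dimethyl carbon, where the positive charge is concentrated, so the net change is a 1,2-shift of oxygen with pyran-to-furan ring contraction and formation of the tertiary alcohol. The closest known reaction type is the solvolytic ring contraction of 2,2-dimethylchroman-3-yl sulfonates through ether-oxygen participation. The C2 stereocentre of the dihydrobenzofuran is controlled by the C3 configuration of 7: one inversion at that carbon, with the later water attack at the neighbouring carbon, converts 3R into 2S. The step needs oxygen participation to win over direct substitution, methyl or hydride shift and elimination toward C4, and needs water capture rather than proton loss; the neopentyl-like position of C3 blocks SN2, the antiperiplanar O1–C2 bond favours the oxygen shift, the gem-dimethyl group directs the opening, and excess water at low temperature with only a weak hindered base favours the carbinol over the isopropenyl compound. The C8 acetyl, twisted out of the ring plane by its two ortho neighbours, should take little electron density from O1.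

Step 6
Reactants: 11 4-hydroxybenzaldehyde
Product: 12 4-(methoxymethoxy)benzaldehyde
Conditions: MOMCl, K2CO3, acetone, rt
Reagents that add atoms: chloromethyl methyl ether (MOMCl), COCCl
Why: Williamson-type O-alkylation of the phenoxide (MOM protection), so that the aldehyde stays electrophilic under the basic aldol conditions.

Step 7
Reactants: 10 1-[(2S)-2-(2-hydroxypropan-2-yl)-6-methoxy-4-(methoxymethoxy)-2,3-dihydro-1-benzofuran-7-yl]ethanone; 12 4-(methoxymethoxy)benzaldehyde
Product: 13 (2E)-1-[(2S)-2-(2-hydroxypropan-2-yl)-6-methoxy-4-(methoxymethoxy)-2,3-dihydro-1-benzofuran-7-yl]-3-[4-(methoxymethoxy)phenyl]prop-2-en-1-one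
Conditions: KOH, EtOH–H2O, rt
Reagents that add atoms: none
Why: Claisen–Schmidt condensation; the methyl ketone enolate adds to the non-enolisable aldehyde and E1cB dehydration gives the conjugated (E)-enone under thermodynamic control, no flavanone can form because no free hydroxyl is ortho to the carbonyl, and the C2 stereocentre carries no acidic hydrogen.

Step 8
Reactants: 13 (2E)-1-[(2S)-2-(2-hydroxypropan-2-yl)-6-methoxy-4-(methoxymethoxy)-2,3-dihydro-1-benzofuran-7-yl]-3-[4-(methoxymethoxy)phenyl]prop-2-en-1-one
Product: 14 (2E)-1-[(2S)-4-hydroxy-2-(2-hydroxypropan-2-yl)-6-methoxy-2,3-dihydro-1-benzofuran-7-yl]-3-(4-hydroxyphenyl)prop-2-en-1-one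
Conditions: 3 M aq. HCl, MeOH, 40 °C
Reagents that add atoms: none
Why: Acid-catalysed methanolysis of both aryl MOM acetals; the tertiary carbinol, whose ionisation is disfavoured by the adjacent ring oxygen, and the (E)-enone should survive dilute acid at mild temperature.

**Compound list**

1 | 1-(2,4-dihydroxy-6-methoxyphenyl)ethanone | COc1cc(O)cc(O)c1C(C)=O | starting material
2 | 1-[2-hydroxy-6-methoxy-4-(methoxymethoxy)phenyl]ethanone | COc1cc(OCOC)cc(O)c1C(C)=O | intermediate
3 | 3-chloro-3-methylbut-1-yne | CC(C)(Cl)C#C | starting material
4 | 1-[2-methoxy-4-(methoxymethoxy)-6-[(2-methylbut-3-yn-2-yl)oxy]phenyl]ethanone (propargyl ether) | COc1cc(OCOC)cc(OC(C)(C)C#C)c1C(C)=O | intermediate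
5 | 1-[7-methoxy-5-(methoxymethoxy)-2,2-dimethyl-2H-chromen-8-yl]ethanone | COc1cc(OCOC)c2c(c1C(C)=O)OC(C)(C)C=C2 | intermediate
6 | 1-[(3R,4R)-3,4-epoxy-7-methoxy-5-(methoxymethoxy)-2,2-dimethyl-3,4-dihydro-2H-chromen-8-yl]ethanone | COc1cc(OCOC)c2c(c1C(C)=O)OC(C)(C)[C@@H]3O[C@H]23 | intermediate
7 | 1-[(3R)-3-hydroxy-7-methoxy-5-(methoxymethoxy)-2,2-dimethyl-3,4-dihydro-2H-chromen-8-yl]ethanone | COc1cc(OCOC)c2c(c1C(C)=O)OC(C)(C)[C@H](O)C2 | intermediate
8 | (3R)-8-acetyl-7-methoxy-5-(methoxymethoxy)-2,2-dimethyl-3,4-dihydro-2H-chromen-3-yl trifluoromethanesulfonate | COc1cc(OCOC)c2c(c1C(C)=O)OC(C)(C)[C@H](OS(=O)(=O)C(F)(F)F)C2 | intermediate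
9 | bridged aryloxiranium triflate: the O+ is bonded to the aryl carbon, to CMe2 and to the former C3 (now S), giving a benzo-fused 6,6-dimethyl-1-oxoniabicyclo[3.1.0]hexane that carries the acetyl, methoxy and MOM-oxy groups | COc1cc(OCOC)c2c(c1C(C)=O)[O+]3C(C)(C)[C@@H]3C2.[O-]S(=O)(=O)C(F)(F)F | intermediate
10 | 1-[(2S)-2-(2-hydroxypropan-2-yl)-6-methoxy-4-(methoxymethoxy)-2,3-dihydro-1-benzofuran-7-yl]ethanone | COc1cc(OCOC)c2c(c1C(C)=O)O[C@H](C(C)(C)O)C2 | intermediate
11 | 4-hydroxybenzaldehyde | O=Cc1ccc(O)cc1 | starting material
12 | 4-(methoxymethoxy)benzaldehyde | COCOc1ccc(C=O)cc1 | intermediate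
13 | (2E)-1-[(2S)-2-(2-hydroxypropan-2-yl)-6-methoxy-4-(methoxymethoxy)-2,3-dihydro-1-benzofuran-7-yl]-3-[4-(methoxymethoxy)phenyl]prop-2-en-1-one | COc1cc(OCOC)c2c(c1C(=O)/C=C/c1ccc(OCOC)cc1)O[C@H](C(C)(C)O)C2 | intermediate
14 | (2E)-1-[(2S)-4-hydroxy-2-(2-hydroxypropan-2-yl)-6-methoxy-2,3-dihydro-1-benzofuran-7-yl]-3-(4-hydroxyphenyl)prop-2-en-1-one | COc1cc(O)c2c(c1C(=O)/C=C/c1ccc(O)cc1)O[C@H](C(C)(C)O)C2 | target

**Step count.** Total: 8 steps. Longest linear sequence: 7 steps (steps 1–5, 7 and 8); step 6 is a one-step side branch.

**Steps most likely to fail, with fallbacks**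

1. Step 5. The opened oxiranium ion may lose a methyl proton faster than water captures it, or the triflate may collapse before water is present, so the tertiary carbinol is not reached cleanly. The fallback separates the two events and sets out from 7. Tf2O and pyridine in CH2Cl2 (−78 °C to rt, no water) should drive the same oxygen-assisted contraction to the elimination product 1-[(2S)-6-methoxy-4-(methoxymethoxy)-2-(prop-1-en-2-yl)-2,3-dihydro-1-benzofuran-7-yl]ethanone F1. Mukaiyama hydration (Co(acac)2 cat., PhSiH3, O2, THF–iPrOH, rt), a Markovnikov hydration of a 1,1-disubstituted alkene that does not touch C2, should then return the route at 10. Any chromene 5 formed by elimination toward C4 can be sent again through steps 3 and 4.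

2. Step 4. Over-reduction of the aryl ketone, or support-induced isomerisation of the very electron-rich benzylic epoxide to a chromanone, may compete with C4–O hydrogenolysis. The fallback sets out from 6. Opening with benzeneselenol (PhSeH, Et3N, EtOH, 0 °C) should occur by SN2 at the benzylic C4, since C3 is shielded by the gem-dimethyl group, and give trans 1-[(3S,4S)-3-hydroxy-7-methoxy-5-(methoxymethoxy)-2,2-dimethyl-4-(phenylselanyl)-3,4-dihydro-2H-chromen-8-yl]ethanone F2. The C3 descriptor changes only through CIP priority; its geometry is untouched. Radical deselenation (Bu3SnH, AIBN, toluene, 80 °C), to which the ketone and the MOM ether are inert, should return the route at 7.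

3. Step 2. O-Alkylation of the hydrogen-bonded, acyl-flanked phenoxide by the tertiary propargylic chloride may be slow and lose material to C-alkylation or to dehydrochlorination of the electrophile. The fallback sets out from 2 and forms the C–C bond first: condensation with commercial 3-methylbut-2-enal (ethylenediammonium diacetate cat., xylene, reflux, or the PhB(OH)2/AcOH-templated variant in toluene with water removal). Knoevenagel-type attack by C3 followed by loss of water and oxa-6π electrocyclisation should lead directly to chromene 5, where the route is rejoined; no new isolable compound arises (F0).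

**Further compounds**

F1 | step 5 | 1-[(2S)-6-methoxy-4-(methoxymethoxy)-2-(prop-1-en-2-yl)-2,3-dihydro-1-benzofuran-7-yl]ethanone | COc1cc(OCOC)c2c(c1C(C)=O)O[C@H](C(C)=C)C2
F2 | step 4 | 1-[(3S,4S)-3-hydroxy-7-methoxy-5-(methoxymethoxy)-2,2-dimethyl-4-(phenylselanyl)-3,4-dihydro-2H-chromen-8-yl]ethanone | COc1cc(OCOC)c2c(c1C(C)=O)OC(C)(C)[C@H](O)[C@H]2[Se]c3ccccc3
F0 | step 2 | none | none
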